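**Plan**

Numbering: tetralin C1 carries the aryl group, C2 and C3 the CH2OH groups, C4 is the benzylic CH2; ring A is the fused benzene (C4a–C8a, OMe on C6, OH on C7), ring B the carbocycle.
Retrosynthesis: the two O-benzyl groups and both CH2OH groups go back to a C2 thioimide and a C3 methyl ester; ring B is then opened at C1–C2 to an acyclic benzhydryl methyl ether carrying an (S)-benzylsuccinate chain; C3 goes back to the C3=C4 alkene of a Stobbe half-ester (cut C4=C3), the aldehyde to an aryl bromide (cut C4a–C4), and the C1–pendant aryl bond to an aryllithium plus an aldehyde.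
Forward: the pendant aryl is joined to ring A at C1, C4 is added by formylation, the Stobbe condensation brings in C3, C2 and both carboxyl carbons, hydrogenation sets C3, and ring B is closed last through C1–C2; reduction and debenzylation finish the route.
Enabling feature: C1 is doubly benzylic and para to both the C6 methoxy group of ring A and the 4-oxygen of the pendant aryl, so its methyl ether ionises to a long-lived cation (a masked para-quinone methide); C2 is α to a carbonyl at the oxidation level of the later CH2OH and is enolised selectively through a chelating thioimide, which is removed in step 7.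
Stereochemistry: C3 comes from catalyst-controlled hydrogenation; C1 and C2 are both created in the ring closure under control of C3 (chair-like, all-equatorial); the carbinol centre made in step 1 is racemic on purpose and is erased on ionisation.

Key step: step 6

Remark: 1 and 2 are taken as catalogue compounds; each is otherwise one O-benzylation away from a commercial phenol (2-bromo-5-hydroxy-4-methoxybenzaldehyde; 4-bromo-2-methoxyphenol).
Abbreviation: Ar* = 4-(benzyloxy)-2-{[4-(benzyloxy)-3-methoxyphenyl](methoxy)methyl}-5-methoxyphenyl. Compounds 4 to 8 and 11 are racemic at the methoxy-bearing benzhydryl carbon, 10 is a diastereomer mixture, and 12 and 13 are pairs of epimers at that carbon, which is written without configuration.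

**Route**

Step 1
Reactants: 1 bromoaldehyde 5-(benzyloxy)-2-bromo-4-methoxybenzaldehyde; 2 aryl bromide 1-(benzyloxy)-4-bromo-2-methoxybenzene
Product: 5 [5-(benzyloxy)-2-bromo-4-methoxyphenyl][4-(benzyloxy)-3-methoxyphenyl]methyl methyl ether (Ar*–Br), via aryllithium 3 (not isolated), via lithium alkoxide 4 (not isolated)
Conditions: 2, n-BuLi, THF, −78 °C; then 1, −78 °C; then MeI, DMPU, −78 °C to rt
Reagents that add atoms: iodomethane (MeI), SMILES CI
Why: Bromine–lithium exchange on 2, 1,2-addition of aryllithium 3 to the aldehyde (faster at −78 °C than exchange with the aryl bromide of 1) and Williamson O-methylation of alkoxide 4 in the same flask install the C1–aryl bond and the later leaving group; the new centre is racemic on purpose because it is ionised in step 6.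

Step 2
Reactants: 5 [5-(benzyloxy)-2-bromo-4-methoxyphenyl][4-(benzyloxy)-3-methoxyphenyl]methyl methyl ether
Product: 8 aldehyde 4-(benzyloxy)-2-{[4-(benzyloxy)-3-methoxyphenyl](methoxy)methyl}-5-methoxybenzaldehyde (Ar*–CHO), via aryllithium 6 (not isolated), via lithium hemiaminolate 7 (not isolated)
Conditions: n-BuLi, THF, −78 °C; then DMF, −78 to 0 °C; aq NH4Cl
Reagents that add atoms: N,N-dimethylformamide, SMILES CN(C)C=O
Why: Bromine–lithium exchange (the aryllithium is stabilised by chelation to the neighbouring methoxy oxygen) and formylation with DMF, a Bouveault-type aldehyde synthesis, place the future C4 on C4a; benzyl and methyl ethers are inert to n-BuLi at −78 °C.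

Step 3
Reactants: 8 aldehyde 4-(benzyloxy)-2-{[4-(benzyloxy)-3-methoxyphenyl](methoxy)methyl}-5-methoxybenzaldehyde; 9 dimethyl succinate
Product: 11 half-ester (3E)-4-Ar*-3-(methoxycarbonyl)but-3-enoic acid, via paraconate lactone 10 (not isolated)
Conditions: NaOMe, MeOH, reflux; then 1 M HCl to pH 4, 0 °C
Reagents that add atoms: none
Why: Stobbe condensation: aldol addition, lactonisation to paraconate 10 and base-induced ring opening should give the (E)-alkylidene half-ester with the free acid on the C2 arm and the ester on C3, which differentiates the two carboxyl groups for steps 5 to 7; the benzhydryl ether is stable to methoxide and should survive a cold, mildly acidic work-up.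

Step 4
Reactants: 11 half-ester (3E)-4-Ar*-3-(methoxycarbonyl)but-3-enoic acid
Product: 12 acid (3S)-4-Ar*-3-(methoxycarbonyl)butanoic acid
Conditions: H2 (5 bar), [Rh(cod)((R,R)-Et-DuPHOS)]OTf (1 mol%), NaOMe (10 mol%), MeOH, rt
Reagents that add atoms: none
Why: Carboxylate-directed asymmetric hydrogenation of the itaconate-type half-ester with a cationic rhodium bisphospholane catalyst should set C3 (S) by catalyst control (the (R,R) ligand antipode is the one expected to give this sense by analogy with β-aryl itaconate half-esters, and the other antipode is equally available), while aryl benzyl ethers and the benzhydryl ether are not hydrogenolysed by homogeneous rhodium.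

Step 5
Reactants: 12 acid (3S)-4-Ar*-3-(methoxycarbonyl)butanoic acid
Product: 13 thioimide methyl (2S)-2-(Ar*-methyl)-4-oxo-4-(2-sulfanylidene-1,3-thiazolidin-3-yl)butanoate
Conditions: 1,3-thiazolidine-2-thione, EDC·HCl, DMAP (cat.), CH2Cl2, 0 °C to rt
Reagents that add atoms: 1,3-thiazolidine-2-thione, SMILES S=C1NCCS1
Why: Carbodiimide coupling (Steglich-type N-acylation) converts only the free C2 carboxyl into the chelating N-acyl thiazolidinethione needed for soft enolisation; the activated carboxyl has a CH2 α-carbon, so the C3 centre next to the untouched methyl ester cannot epimerise.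

Step 6
Reactants: 13 thioimide methyl (2S)-2-(Ar*-methyl)-4-oxo-4-(2-sulfanylidene-1,3-thiazolidin-3-yl)butanoate
Product: 15 tetralin methyl (2S,3S,4R)-6-(benzyloxy)-4-[4-(benzyloxy)-3-methoxyphenyl]-7-methoxy-3-(2-sulfanylidene-1,3-thiazolidine-3-carbonyl)-1,2,3,4-tetrahydronaphthalene-2-carboxylate (1R,2S,3S in the numbering of the plan), via benzhydryl cation triflate 14 (not isolated)
Conditions: (Me3P)2NiCl2 (10 mol%), Et3SiOTf (1.5 equiv), 2,6-lutidine (1.5 equiv), CH2Cl2 (0.02 M), −20 to 0 °C
Reagents that add atoms: none
Why: Et3SiOTf removes methoxide from either C1 epimer of 13 to give the same planar, doubly benzylic cation 14 (stabilised by the C6 methoxy group of ring A and by the para benzyloxy group of the pendant aryl), while the nickel triflate formed in situ chelates the thioimide so that 2,6-lutidine enolises C2 alone, and the chelated Z enolate then collapses onto C1 in an SN1-type alkylation. The closest known reaction type is the direct nickel-catalysed alkylation of N-acyl thiazolidinethiones with diarylmethyl methyl ethers, run here intramolecularly. Ring B closes in a 6-exo-trig mode that is also exo for the enolate (6-enolexo), so both π systems stay outside the new ring. C2 is controlled by C3: in the chair-like transition state the C3–H bond lies in the enolate plane (allylic 1,3-strain), the tether attacks from the C4 side, and the C2 acyl and C3 CO2Me groups should both end up equatorial and trans. C1 is controlled by the cation geometry: the pendant aryl points away from the ortho side chain toward C8–H and so becomes pseudo-equatorial, trans to C2 and cis to the C3 substituent, which together should give (1R,2S,3S). The step needs site-selective enolisation (secured by the thioimide, since the C3–H next to the methyl ester is not acidic enough under soft enolisation) and capture of the cation ahead of intermolecular alkylation (secured by dilution); a minor C2 epimer could be corrected with mild base because C2–H is the more acidic position.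

Step 7
Reactants: 15 tetralin methyl (2S,3S,4R)-6-(benzyloxy)-4-[4-(benzyloxy)-3-methoxyphenyl]-7-methoxy-3-(2-sulfanylidene-1,3-thiazolidine-3-carbonyl)-1,2,3,4-tetrahydronaphthalene-2-carboxylate
Product: 16 diol [(1R,2S,3S)-7-(benzyloxy)-1-[4-(benzyloxy)-3-methoxyphenyl]-6-methoxy-1,2,3,4-tetrahydronaphthalene-2,3-diyl]dimethanol
Conditions: LiBH4, THF–MeOH, 0 °C to rt
Reagents that add atoms: none
Why: LiBH4 reduces the activated thioimide (releasing the thiazolidinethione) and the methyl ester to the two primary alcohols in one operation without touching benzyl ethers; hydride attack on the thioimide is much faster than enolisation at C2, so no stereocentre is at risk.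

Step 8
Reactants: 16 diol [(1R,2S,3S)-7-(benzyloxy)-1-[4-(benzyloxy)-3-methoxyphenyl]-6-methoxy-1,2,3,4-tetrahydronaphthalene-2,3-diyl]dimethanol
Product: 17 target (6S,7S,8R)-8-(4-hydroxy-3-methoxyphenyl)-6,7-bis(hydroxymethyl)-3-methoxy-5,6,7,8-tetrahydronaphthalen-2-ol
Conditions: H2 (1 atm), 10% Pd/C, EtOAc–MeOH, rt
Reagents that add atoms: none
Why: Hydrogenolysis of the two aryl benzyl ethers over palladium metal on carbon frees both phenols; the diol carries no benzylic C–O bond and the C1–H and C1–aryl bonds are inert, so the three stereocentres are untouched (16 is chromatographed first to remove traces of the sulfur auxiliary).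

**Compound list**

1 | 5-(benzyloxy)-2-bromo-4-methoxybenzaldehyde | O=Cc1cc(OCc2ccccc2)c(OC)cc1Br | starting material
2 | 1-(benzyloxy)-4-bromo-2-methoxybenzene | COc1cc(Br)ccc1OCc1ccccc1 | starting material
3 | [4-(benzyloxy)-3-methoxyphenyl]lithium | COc1cc([Li])ccc1OCc1ccccc1 | intermediate (not isolated)
4 | lithium [5-(benzyloxy)-2-bromo-4-methoxyphenyl][4-(benzyloxy)-3-methoxyphenyl]methanolate (racemic) | COc1cc(C(O[Li])c2cc(OCc3ccccc3)c(OC)cc2Br)ccc1OCc1ccccc1 | intermediate (not isolated)
5 | [5-(benzyloxy)-2-bromo-4-methoxyphenyl][4-(benzyloxy)-3-methoxyphenyl]methyl methyl ether, Ar*–Br (racemic) | COc1cc(C(OC)c2cc(OCc3ccccc3)c(OC)cc2Br)ccc1OCc1ccccc1 | intermediate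
6 | aryllithium Ar*–Li (racemic) | COc1cc(C(OC)c2cc(OCc3ccccc3)c(OC)cc2[Li])ccc1OCc1ccccc1 | intermediate (not isolated)
7 | lithium hemiaminolate Ar*–CH(OLi)NMe2 | COc1cc(C(OC)c2cc(OCc3ccccc3)c(OC)cc2C(O[Li])N(C)C)ccc1OCc1ccccc1 | intermediate (not isolated)
8 | 4-(benzyloxy)-2-{[4-(benzyloxy)-3-methoxyphenyl](methoxy)methyl}-5-methoxybenzaldehyde, Ar*–CHO (racemic) | COc1cc(C(OC)c2cc(OCc3ccccc3)c(OC)cc2C=O)ccc1OCc1ccccc1 | intermediate
9 | dimethyl succinate | COC(=O)CCC(=O)OC | starting material
10 | methyl 2-Ar*-5-oxooxolane-3-carboxylate (paraconate lactone, diastereomer mixture) | COC(=O)C1CC(=O)OC1c1cc(OC)c(OCc2ccccc2)cc1C(OC)c1ccc(OCc2ccccc2)c(OC)c1 | intermediate (not isolated)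
11 | (3E)-4-Ar*-3-(methoxycarbonyl)but-3-enoic acid (racemic at the benzhydryl carbon) | COc1cc(C(OC)c2cc(OCc3ccccc3)c(OC)cc2/C=C(/C(=O)OC)CC(=O)O)ccc1OCc1ccccc1 | intermediate
12 | (3S)-4-Ar*-3-(methoxycarbonyl)butanoic acid (both epimers at the benzhydryl carbon) | COc1cc(C(OC)c2cc(OCc3ccccc3)c(OC)cc2C[C@H](C(=O)OC)CC(=O)O)ccc1OCc1ccccc1 | intermediate
13 | methyl (2S)-2-(Ar*-methyl)-4-oxo-4-(2-sulfanylidene-1,3-thiazolidin-3-yl)butanoate (both epimers at the benzhydryl carbon) | COc1cc(C(OC)c2cc(OCc3ccccc3)c(OC)cc2C[C@H](C(=O)OC)CC(=O)N2CCSC2=S)ccc1OCc1ccccc1 | intermediate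
14 | benzhydryl cation of 13 (methoxide removed from the benzhydryl carbon) as its triflate | COc1cc([CH+]c2cc(OCc3ccccc3)c(OC)cc2C[C@H](C(=O)OC)CC(=O)N2CCSC2=S)ccc1OCc1ccccc1.[O-]S(=O)(=O)C(F)(F)F | intermediate (not isolated)
15 | methyl (2S,3S,4R)-6-(benzyloxy)-4-[4-(benzyloxy)-3-methoxyphenyl]-7-methoxy-3-(2-sulfanylidene-1,3-thiazolidine-3-carbonyl)-1,2,3,4-tetrahydronaphthalene-2-carboxylate | COc1cc([C@@H]2c3cc(OCc4ccccc4)c(OC)cc3C[C@H](C(=O)OC)[C@H]2C(=O)N2CCSC2=S)ccc1OCc1ccccc1 | intermediate
16 | [(1R,2S,3S)-7-(benzyloxy)-1-[4-(benzyloxy)-3-methoxyphenyl]-6-methoxy-1,2,3,4-tetrahydronaphthalene-2,3-diyl]dimethanol | COc1cc([C@@H]2c3cc(OCc4ccccc4)c(OC)cc3C[C@H](CO)[C@H]2CO)ccc1OCc1ccccc1 | intermediate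
17 | (6S,7S,8R)-8-(4-hydroxy-3-methoxyphenyl)-6,7-bis(hydroxymethyl)-3-methoxy-5,6,7,8-tetrahydronaphthalen-2-ol (isolariciresinol, 1R,2S,3S in the numbering of the plan) | COc1cc([C@@H]2c3cc(O)c(OC)cc3C[C@H](CO)[C@H]2CO)ccc1O | target

**Summary**

Total step count: 8. Longest linear sequence: 8 steps (1 or 2 to 17).

Steps most likely to fail:

Step 6. The cation may persist without being captured if enolisation is slow, which would open intermolecular alkylation, or the ring may close with poor facial selectivity at C1; diastereomers would have to be separated at 15 before going on. The fallback replaces the metal enolate by enamine catalysis. Setting out from 13, DIBAL-H (CH2Cl2, −78 °C) should reduce the thioimide selectively to the aldehyde methyl (2S)-2-(Ar*-methyl)-4-oxobutanoate F1. A secondary amine (pyrrolidine, 20 mol%) with In(OTf)3 (10 mol%) in CH2Cl2 should then form the C2 enamine while the Lewis acid ionises the benzhydryl ether, and SN1-type α-alkylation closes ring B to methyl (2S,3S,4R)-6-(benzyloxy)-4-[4-(benzyloxy)-3-methoxyphenyl]-3-formyl-7-methoxy-1,2,3,4-tetrahydronaphthalene-2-carboxylate F2, whose C2 centre can equilibrate to the trans arrangement through the enamine. LiBH4 reduces the aldehyde and the ester of F2 together, and the route is rejoined at 16.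

Step 4. Hydrogen delivery may be slow or poorly face-selective because the bulky ortho benzhydryl group hinders chelation of the carboxylate and alkene to rhodium. The fallback moves the stereocontrol from the catalyst to an auxiliary in the ring closure and sets C3 afterwards. Setting out from 11, EDC/DMAP coupling with (4S)-4-isopropyl-1,3-thiazolidine-2-thione gives the unsaturated thioimide methyl (2E)-3-Ar*-2-{2-[(4S)-4-isopropyl-2-sulfanylidene-1,3-thiazolidin-3-yl]-2-oxoethyl}prop-2-enoate F3. The conditions of step 6 should close ring B to methyl (3S,4R)-6-(benzyloxy)-4-[4-(benzyloxy)-3-methoxyphenyl]-3-[(4S)-4-isopropyl-2-sulfanylidene-1,3-thiazolidine-3-carbonyl]-7-methoxy-3,4-dihydronaphthalene-2-carboxylate F4; the auxiliary is expected to fix C2 by the chelate model (its antipode is equally available) and the ring closure to place the aryl trans. DIBAL-H (excess, CH2Cl2, −78 to 0 °C) reduces thioimide and enoate to the allylic diol [(1R,2S)-7-(benzyloxy)-1-[4-(benzyloxy)-3-methoxyphenyl]-6-methoxy-1,2-dihydronaphthalene-2,3-diyl]dimethanol F5. Hydrogenation with [Ir(cod)(PCy3)(py)]PF6 (H2 1 atm, CH2Cl2), directed by the C2 hydroxymethyl group, should deliver hydrogen to C3 on the face of that group, so the C3 hydroxymethyl ends up trans and the route is rejoined at 16.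

Step 3. Aldol addition to the hindered ortho-substituted aldehyde may be slow, the lactone opening may erode the alkene geometry, and the benzhydryl methoxy group may exchange during acidification. The fallback replaces the condensation by an olefination whose reagent already differentiates the carboxyl groups. Setting out from 8, Horner–Wadsworth–Emmons reaction with 4-allyl 1-methyl 2-(dimethoxyphosphoryl)butanedioate (NaH, THF, 0 °C to rt; the reagent is made from trimethyl phosphonoacetate and allyl bromoacetate) should give 4-allyl 1-methyl (2E)-2-(Ar*-methylidene)butanedioate F6. Pd(PPh3)4 with morpholine (THF, rt) then removes the allyl group under neutral conditions, and the route is rejoined at 11.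

Further compounds
F1 | step 6 | methyl (2S)-2-(Ar*-methyl)-4-oxobutanoate | COc1cc(C(OC)c2cc(OCc3ccccc3)c(OC)cc2C[C@H](C(=O)OC)CC=O)ccc1OCc1ccccc1
F2 | step 6 | methyl (2S,3S,4R)-6-(benzyloxy)-4-[4-(benzyloxy)-3-methoxyphenyl]-3-formyl-7-methoxy-1,2,3,4-tetrahydronaphthalene-2-carboxylate | COc1cc([C@@H]2c3cc(OCc4ccccc4)c(OC)cc3C[C@H](C(=O)OC)[C@H]2C=O)ccc1OCc1ccccc1
F3 | step 4 | methyl (2E)-3-Ar*-2-{2-[(4S)-4-isopropyl-2-sulfanylidene-1,3-thiazolidin-3-yl]-2-oxoethyl}prop-2-enoate | COc1cc(C(OC)c2cc(OCc3ccccc3)c(OC)cc2/C=C(/C(=O)OC)CC(=O)N2[C@@H](C(C)C)CSC2=S)ccc1OCc1ccccc1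
F4 | step 4 | methyl (3S,4R)-6-(benzyloxy)-4-[4-(benzyloxy)-3-methoxyphenyl]-3-[(4S)-4-isopropyl-2-sulfanylidene-1,3-thiazolidine-3-carbonyl]-7-methoxy-3,4-dihydronaphthalene-2-carboxylate | COc1cc([C@@H]2c3cc(OCc4ccccc4)c(OC)cc3C=C(C(=O)OC)[C@H]2C(=O)N2[C@@H](C(C)C)CSC2=S)ccc1OCc1ccccc1
F5 | step 4 | [(1R,2S)-7-(benzyloxy)-1-[4-(benzyloxy)-3-methoxyphenyl]-6-methoxy-1,2-dihydronaphthalene-2,3-diyl]dimethanol | COc1cc([C@@H]2c3cc(OCc4ccccc4)c(OC)cc3C=C(CO)[C@H]2CO)ccc1OCc1ccccc1
F6 | step 3 | 4-allyl 1-methyl (2E)-2-(Ar*-methylidene)butanedioate | COc1cc(C(OC)c2cc(OCc3ccccc3)c(OC)cc2/C=C(/C(=O)OC)CC(=O)OCC=C)ccc1OCc1ccccc1
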